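**Plan**

- Enabling feature: ring A carries oxygen on C5 and C7, meta to each other across C6–H, with C8–OMe alongside. This is the pattern left when a ketone carbon (C7) and an ester carbonyl (C5) are joined through a methyl carbon (C6). Ring A is fused at C4a–C8a to ring C, the 3-hydroxy-4-pyranone found in kojic acid.
- Retrosynthetic cuts, in order: the 7-O–prenyl bond and two SEM acetals; C5–C6 (intramolecular Claisen); C7–C8 (lateral acylation); C4a–C5 (carbonylation of a C–I bond); C2–C1' (Suzuki coupling). This leads back to kojic acid, a guaiacyl boronate, 1-acetylimidazole, CO/MeOH and prenyl bromide.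
- Forward order: ring C is bought as kojic acid; ring B is attached by cross-coupling; the ester and the CH(OMe)COCH3 chain are placed on the two remaining pyranone carbons; ring A is closed last; 7-O-prenylation and SEM removal finish the route.
- Stereochemistry: the target has no stereocentre and no E/Z element, so no enantiomer needs to be selected. The only sp3 stereocentre on the way (C8 in 11 and 12) is racemic and becomes aromatic.

Key step: step 9

**Remarks**

- SEM-oxy means [2-(trimethylsilyl)ethoxy]methoxy, OCH2OCH2CH2SiMe3.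
- Monocyclic pyranones are numbered as in kojic acid: O1, C2 bears the CH2O carbon, C4 is the carbonyl, C5 bears oxygen, C6 bears Br or aryl.
- Compounds 5 and 10 are assumed to be commercially available.

**Route**

Step 1
Reactants: 1 kojic acid
Product: 2 6-bromo-5-hydroxy-2-(hydroxymethyl)-4H-pyran-4-one
Conditions: NBS (1.0 equiv), DMF, 0 °C → rt, dark
Reagents that add atoms: N-bromosuccinimide, O=C1CCC(=O)N1Br
Why: Electrophilic bromination of the enol should occur at C6, the carbon ortho to the free 5-OH where kojic acid undergoes its electrophilic substitutions, leaving the less activated C3–H untouched.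

Step 2
Reactants: 2 6-bromo-5-hydroxy-2-(hydroxymethyl)-4H-pyran-4-one
Product: 3 6-bromo-2-(hydroxymethyl)-5-(SEM-oxy)-4H-pyran-4-one
Conditions: SEMCl (1.05 equiv), K2CO3, DMF, 0 °C → rt
Reagents that add atoms: 2-(trimethylsilyl)ethoxymethyl chloride, C[Si](C)(C)CCOCCl
Why: Williamson-type O-alkylation; carbonate deprotonates only the acidic enolic 5-OH and not the primary alcohol, so the SEM acetal should form on O5 alone.

Step 3
Reactants: 3 6-bromo-2-(hydroxymethyl)-5-(SEM-oxy)-4H-pyran-4-one
Product: 4 6-bromo-2-(methoxymethyl)-5-(SEM-oxy)-4H-pyran-4-one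
Conditions: MeI (excess), Ag2O, 4 Å MS, CH2Cl2, 40 °C, dark
Reagents that add atoms: iodomethane, CI
Why: Purdie methylation etherifies the primary alcohol under near-neutral conditions, which avoids a free alkoxide that could displace the vinylogous acyl bromide at C6.

Step 4
Reactants: 5 2-methoxy-4-(4,4,5,5-tetramethyl-1,3,2-dioxaborolan-2-yl)phenol
Product: 6 2-[3-methoxy-4-(SEM-oxy)phenyl]-4,4,5,5-tetramethyl-1,3,2-dioxaborolane
Conditions: SEMCl, i-Pr2NEt, CH2Cl2, 0 °C → rt
Reagents that add atoms: 2-(trimethylsilyl)ethoxymethyl chloride, C[Si](C)(C)CCOCCl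
Why: Amine-mediated acetalisation of a phenol with a chloromethyl ether (SEM protection); the pinacol boronate is inert to these conditions.

Step 5
Reactants: 4 6-bromo-2-(methoxymethyl)-5-(SEM-oxy)-4H-pyran-4-one; 6 2-[3-methoxy-4-(SEM-oxy)phenyl]-4,4,5,5-tetramethyl-1,3,2-dioxaborolane
Product: 7 6-[3-methoxy-4-(SEM-oxy)phenyl]-2-(methoxymethyl)-5-(SEM-oxy)-4H-pyran-4-one
Conditions: Pd(dppf)Cl2 (5 mol %), K2CO3, 1,4-dioxane/H2O (5:1), 80 °C
Reagents that add atoms: none
Why: Suzuki–Miyaura coupling; the C6–Br bond of a β-bromo enone undergoes ready oxidative addition, and the SEM and methyl ethers are stable to aqueous carbonate.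

Step 6
Reactants: 7 6-[3-methoxy-4-(SEM-oxy)phenyl]-2-(methoxymethyl)-5-(SEM-oxy)-4H-pyran-4-one
Product: 8 3-iodo-6-[3-methoxy-4-(SEM-oxy)phenyl]-2-(methoxymethyl)-5-(SEM-oxy)-4H-pyran-4-one
Conditions: NIS (1.1 equiv), TFA (10 mol %), MeCN, 0 °C → rt, dark
Reagents that add atoms: N-iodosuccinimide, O=C1CCC(=O)N1I
Why: Electrophilic iodination should take the only ring C–H, C3, the nucleophilic α-carbon of the vinylogous ester O1–C2=C3–C4=O, as in the 3-iodination of flavones; the aryl ring is conjugated to the electron-poor pyranone and should react more slowly.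

Step 7
Reactants: 8 3-iodo-6-[3-methoxy-4-(SEM-oxy)phenyl]-2-(methoxymethyl)-5-(SEM-oxy)-4H-pyran-4-one
Product: 9 methyl 6-[3-methoxy-4-(SEM-oxy)phenyl]-2-(methoxymethyl)-4-oxo-5-(SEM-oxy)-4H-pyran-3-carboxylate
Conditions: Pd(OAc)2 (5 mol %), Xantphos (6 mol %), CO (1 atm), MeOH, Et3N, DMF, 70 °C
Reagents that add atoms: carbon monoxide, [C-]#[O+]; methanol, CO
Why: Palladium-catalysed alkoxycarbonylation (Heck carbonylation) of an α-iodo enone should deliver the methyl ester by oxidative addition, CO insertion and methanolysis, under conditions to which the SEM acetals are inert.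

Step 8
Reactants: 9 methyl 6-[3-methoxy-4-(SEM-oxy)phenyl]-2-(methoxymethyl)-4-oxo-5-(SEM-oxy)-4H-pyran-3-carboxylate; 10 1-acetylimidazole
Product: 11 methyl 2-(1-methoxy-2-oxopropyl)-6-[3-methoxy-4-(SEM-oxy)phenyl]-4-oxo-5-(SEM-oxy)-4H-pyran-3-carboxylate (racemic)
Conditions: LiHMDS (2.1 equiv), THF, −78 °C; then 10 (1.5 equiv), −78 → −20 °C; AcOH, −78 °C
Reagents that add atoms: none
Why: Vinylogous (lateral) deprotonation of the 2-CH2OMe group, acidified through C2=C3 by both the C4 ketone and the C3 ester, gives a dienolate that should be C-acylated at the exocyclic carbon by the acyl imidazole (Claisen-type lateral acylation as known for 2-alkyl-4-pyranones and 2-methylchromones), the second equivalent of base holding the more acidic product as its enolate until the cold quench.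

Step 9
Reactants: 11 methyl 2-(1-methoxy-2-oxopropyl)-6-[3-methoxy-4-(SEM-oxy)phenyl]-4-oxo-5-(SEM-oxy)-4H-pyran-3-carboxylate (racemic)
Product: 13 5,7-dihydroxy-8-methoxy-2-[3-methoxy-4-(SEM-oxy)phenyl]-3-(SEM-oxy)-4H-chromen-4-one, via triketone tautomer 12 (not isolated)
Conditions: LDA (3 equiv), THF, −78 → 0 °C; AcOH
Reagents that add atoms: none
Why: LDA should first remove the most acidic proton, C8–H of the side chain, and then a proton of the methyl ketone, giving a dianion whose terminal enolate carbon (future C6) adds to the ester carbonyl on the neighbouring pyranone carbon (future C5); loss of methoxide gives triketone 12 as its enolate, which tautomerises to the 5,7-dihydroxy arene. The closest known reaction type is the intramolecular Claisen (Dieckmann-type) condensation of ortho-(2-oxopropyl)aryl esters to 1,3-dihydroxyarenes, as in the conversion of 2-acetonylbenzoates into naphthalene-1,3-diols and in polyketide-type resorcinol syntheses. Ring A closes in a 6-exo-trig mode through C6, C7, C8, C8a, C4a and C5. No stereocentre is formed, and the racemic C8 centre of 11 becomes an aromatic carbon. The step needs C–C bond formation from the methyl terminus only: the C8 carbanion could reach the ester only through a four-membered ring, and attack through the enolate oxygen is reversible in the presence of methoxide, whereas C-acylation ends irreversibly in the aromatic bis-phenoxide. Forming the dianion fully at −78 °C before warming keeps the side-chain ketone masked as its enolate, so the liberated methoxide should not cleave the acetyl group.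

Step 10
Reactants: 13 5,7-dihydroxy-8-methoxy-2-[3-methoxy-4-(SEM-oxy)phenyl]-3-(SEM-oxy)-4H-chromen-4-one; 14 prenyl bromide (1-bromo-3-methylbut-2-ene)
Product: 15 5-hydroxy-8-methoxy-2-[3-methoxy-4-(SEM-oxy)phenyl]-7-[(3-methylbut-2-en-1-yl)oxy]-3-(SEM-oxy)-4H-chromen-4-one
Conditions: K2CO3 (1.5 equiv), 14 (1.1 equiv), acetone, rt → 40 °C
Reagents that add atoms: none
Why: Williamson etherification under mild carbonate conditions should alkylate the free 7-OH selectively, because the 5-OH is hydrogen-bonded to the C4 carbonyl and far less nucleophilic, the usual outcome for 5,7-dihydroxyflavones.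

Step 11
Reactants: 15 5-hydroxy-8-methoxy-2-[3-methoxy-4-(SEM-oxy)phenyl]-7-[(3-methylbut-2-en-1-yl)oxy]-3-(SEM-oxy)-4H-chromen-4-one
Product: 16 3,5-dihydroxy-2-(4-hydroxy-3-methoxyphenyl)-8-methoxy-7-[(3-methylbut-2-en-1-yl)oxy]-4H-chromen-4-one (CNP0210396.0)
Conditions: TBAF (1 M in THF, excess), DMPU, 50 °C; AcOH
Reagents that add atoms: none
Why: Fluoride-induced β-elimination of both 2-(trimethylsilyl)ethoxymethyl acetals (SEM cleavage) should release the 3- and 4'-hydroxyls without acid, so the acid-labile aryl prenyl ether survives.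

**Compound list**

1 | kojic acid, 5-hydroxy-2-(hydroxymethyl)-4H-pyran-4-one | OCc1cc(=O)c(O)co1 | starting material
2 | 6-bromo-5-hydroxy-2-(hydroxymethyl)-4H-pyran-4-one | OCc1cc(=O)c(O)c(Br)o1 | intermediate
3 | 6-bromo-2-(hydroxymethyl)-5-(SEM-oxy)-4H-pyran-4-one | OCc1cc(=O)c(OCOCC[Si](C)(C)C)c(Br)o1 | intermediate
4 | 6-bromo-2-(methoxymethyl)-5-(SEM-oxy)-4H-pyran-4-one | COCc1cc(=O)c(OCOCC[Si](C)(C)C)c(Br)o1 | intermediate
5 | 2-methoxy-4-(4,4,5,5-tetramethyl-1,3,2-dioxaborolan-2-yl)phenol | COc1cc(B2OC(C)(C)C(C)(C)O2)ccc1O | starting material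
6 | 2-[3-methoxy-4-(SEM-oxy)phenyl]-4,4,5,5-tetramethyl-1,3,2-dioxaborolane | COc1cc(B2OC(C)(C)C(C)(C)O2)ccc1OCOCC[Si](C)(C)C | intermediate
7 | 6-[3-methoxy-4-(SEM-oxy)phenyl]-2-(methoxymethyl)-5-(SEM-oxy)-4H-pyran-4-one | COCc1cc(=O)c(OCOCC[Si](C)(C)C)c(-c2ccc(OCOCC[Si](C)(C)C)c(OC)c2)o1 | intermediate
8 | 3-iodo-6-[3-methoxy-4-(SEM-oxy)phenyl]-2-(methoxymethyl)-5-(SEM-oxy)-4H-pyran-4-one | COCc1oc(-c2ccc(OCOCC[Si](C)(C)C)c(OC)c2)c(OCOCC[Si](C)(C)C)c(=O)c1I | intermediate
9 | methyl 6-[3-methoxy-4-(SEM-oxy)phenyl]-2-(methoxymethyl)-4-oxo-5-(SEM-oxy)-4H-pyran-3-carboxylate | COCc1oc(-c2ccc(OCOCC[Si](C)(C)C)c(OC)c2)c(OCOCC[Si](C)(C)C)c(=O)c1C(=O)OC | intermediate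
10 | 1-acetylimidazole | CC(=O)n1ccnc1 | starting material
11 | methyl 2-(1-methoxy-2-oxopropyl)-6-[3-methoxy-4-(SEM-oxy)phenyl]-4-oxo-5-(SEM-oxy)-4H-pyran-3-carboxylate (racemic) | COC(=O)c1c(C(OC)C(C)=O)oc(-c2ccc(OCOCC[Si](C)(C)C)c(OC)c2)c(OCOCC[Si](C)(C)C)c1=O | intermediate
12 | 8-methoxy-2-[3-methoxy-4-(SEM-oxy)phenyl]-3-(SEM-oxy)-6H-chromene-4,5,7(8H)-trione (racemic, keto tautomer of 13) | COC1C(=O)CC(=O)c2c1oc(-c3ccc(OCOCC[Si](C)(C)C)c(OC)c3)c(OCOCC[Si](C)(C)C)c2=O | intermediate
13 | 5,7-dihydroxy-8-methoxy-2-[3-methoxy-4-(SEM-oxy)phenyl]-3-(SEM-oxy)-4H-chromen-4-one | COc1cc(-c2oc3c(OC)c(O)cc(O)c3c(=O)c2OCOCC[Si](C)(C)C)ccc1OCOCC[Si](C)(C)C | intermediate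
14 | prenyl bromide, 1-bromo-3-methylbut-2-ene | CC(C)=CCBr | starting material
15 | 5-hydroxy-8-methoxy-2-[3-methoxy-4-(SEM-oxy)phenyl]-7-[(3-methylbut-2-en-1-yl)oxy]-3-(SEM-oxy)-4H-chromen-4-one | COc1cc(-c2oc3c(OC)c(OCC=C(C)C)cc(O)c3c(=O)c2OCOCC[Si](C)(C)C)ccc1OCOCC[Si](C)(C)C | intermediate
16 | 3,5-dihydroxy-2-(4-hydroxy-3-methoxyphenyl)-8-methoxy-7-[(3-methylbut-2-en-1-yl)oxy]-4H-chromen-4-one | COc1cc(-c2oc3c(OC)c(OCC=C(C)C)cc(O)c3c(=O)c2O)ccc1O | target

**Step count and risks**

Total step count: 11. Longest linear sequence: 10 steps (steps 1–3 and 5–11, from kojic acid); step 4 prepares the coupling partner.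

Steps most likely to fail:

Step 8. The delocalised dienolate of 9 may be acylated on oxygen or at C3 instead of the exocyclic carbon, or may be too stabilised to add to the acyl donor, and proton transfer to the product may stall conversion. The fallback sets out from 8 and returns at 11. The acetyl group is introduced before the ester, on the iodide, whose lateral anion is not stabilised by an ester and should behave as an ordinary 2-alkyl-4-pyranone dienolate. LiHMDS (THF, −78 °C) followed by 10 should give 1-{3-iodo-6-[3-methoxy-4-(SEM-oxy)phenyl]-4-oxo-5-(SEM-oxy)-4H-pyran-2-yl}-1-methoxypropan-2-one F1. Methoxycarbonylation of F1 under the conditions of step 7, with methanol in large excess so that the acylpalladium is captured by solvent, then leads to 11.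

Step 9. The terminal enolate may not form cleanly next to the far more acidic C8–H, the conjugated methyl ester may be too weak an acyl donor, or the strong base may degrade the pyranone. The fallback sets out from 8 and returns at 13. The ester is exchanged for an aryl ester so that ring closure can run under mild, equilibrating base, as in Baker–Venkataraman-type acyl transfers. Carbonylation of 8 with phenol in place of methanol (Pd(OAc)2, Xantphos, CO, PhOH, Et3N) should give phenyl 6-[3-methoxy-4-(SEM-oxy)phenyl]-2-(methoxymethyl)-4-oxo-5-(SEM-oxy)-4H-pyran-3-carboxylate F2. Lateral acylation as in step 8 should give phenyl 2-(1-methoxy-2-oxopropyl)-6-[3-methoxy-4-(SEM-oxy)phenyl]-4-oxo-5-(SEM-oxy)-4H-pyran-3-carboxylate F3. Treatment of F3 with DBU or Cs2CO3 in MeCN at rt, where a small equilibrium share of the terminal enolate suffices and phenoxide is the leaving group, should close ring A to 13.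

Step 6. Iodination may compete on the alkoxy-substituted aryl ring, and the acid additive may erode a SEM acetal. The fallback sets out from 4 and returns at 9. The iodine is placed before the arene is present. NIS on 4 should give 6-bromo-3-iodo-2-(methoxymethyl)-5-(SEM-oxy)-4H-pyran-4-one F4, in which C3 is the only ring C–H. Chemoselective methoxycarbonylation of the C–I bond at 40–50 °C (Pd(PPh3)2Cl2, CO, MeOH, Et3N) should give methyl 6-bromo-2-(methoxymethyl)-4-oxo-5-(SEM-oxy)-4H-pyran-3-carboxylate F5. Suzuki coupling of F5 with 6 under the conditions of step 5 then gives 9.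

**Further compounds**

F1 | step 8 | 1-{3-iodo-6-[3-methoxy-4-(SEM-oxy)phenyl]-4-oxo-5-(SEM-oxy)-4H-pyran-2-yl}-1-methoxypropan-2-one (racemic) | COC(C(C)=O)c1oc(-c2ccc(OCOCC[Si](C)(C)C)c(OC)c2)c(OCOCC[Si](C)(C)C)c(=O)c1I
F2 | step 9 | phenyl 6-[3-methoxy-4-(SEM-oxy)phenyl]-2-(methoxymethyl)-4-oxo-5-(SEM-oxy)-4H-pyran-3-carboxylate | COCc1oc(-c2ccc(OCOCC[Si](C)(C)C)c(OC)c2)c(OCOCC[Si](C)(C)C)c(=O)c1C(=O)Oc1ccccc1
F3 | step 9 | phenyl 2-(1-methoxy-2-oxopropyl)-6-[3-methoxy-4-(SEM-oxy)phenyl]-4-oxo-5-(SEM-oxy)-4H-pyran-3-carboxylate (racemic) | COC(C(C)=O)c1oc(-c2ccc(OCOCC[Si](C)(C)C)c(OC)c2)c(OCOCC[Si](C)(C)C)c(=O)c1C(=O)Oc1ccccc1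
F4 | step 6 | 6-bromo-3-iodo-2-(methoxymethyl)-5-(SEM-oxy)-4H-pyran-4-one | COCc1oc(Br)c(OCOCC[Si](C)(C)C)c(=O)c1I
F5 | step 6 | methyl 6-bromo-2-(methoxymethyl)-4-oxo-5-(SEM-oxy)-4H-pyran-3-carboxylate | COCc1oc(Br)c(OCOCC[Si](C)(C)C)c(=O)c1C(=O)OC
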